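**Retrosynthetic overview**
1. Target 21 ⇐ O‑acetylation of hydroxy acid 19 ⇐ saponification of methyl ester 17.
2. Prenyl terminus of 17 ⇐ cross‑metathesis of the terminal alkene of 15 with 2‑methylbut‑2‑ene.
3. Key C4'–C5' bond and the (R)‑carbinol of 15 ⇐ reagent‑controlled asymmetric carbonyl allylation (Brown allylboration) of (E)‑enal 10.
4. Enal 10 ⇐ cross‑metathesis of allyl arene 8 with methacrolein; 8 ⇐ Wittig olefination of aldehyde 6.
5. 6 ⇐ O‑allylation, aromatic Claisen rearrangement and O‑methylation of 4‑hydroxybenzaldehyde. No ring is formed; the benzene ring is bought.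

Assumption: the SMILES is read as the (4R)‑acetate with both C=C bonds E. "Ipc" means the isopinocampheyl group derived from (−)‑α‑pinene, defined by the SMILES of 12. Material of ≥95 % ee after step 6 (chiral HPLC on 15) is carried on as the single enantiomer.

**Step 1**
Reactants: 1 4‑hydroxybenzaldehyde; 2 allyl bromide
Product: 3 4‑(prop‑2‑en‑1‑yloxy)benzaldehyde
Conditions: K2CO3, acetone, reflux
Reagents that add atoms: none
Why: Williamson ether synthesis, in which the acidic para‑formyl phenol is cleanly O‑alkylated by the primary allylic bromide (SN2).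

**Step 2**
Reactants: 3 4‑(prop‑2‑en‑1‑yloxy)benzaldehyde
Product: 5 4‑hydroxy‑3‑(prop‑2‑en‑1‑yl)benzaldehyde, via dienone tautomer 4 (not isolated)
Conditions: neat, degassed, N2, 200–210 °C, 6 h
Reagents that add atoms: none
Why: aromatic Claisen [3,3]‑sigmatropic rearrangement to one of the two equivalent ortho positions, followed by rearomatising tautomerisation of the dienone; no stereocentre persists.

**Step 3**
Reactants: 5 4‑hydroxy‑3‑(prop‑2‑en‑1‑yl)benzaldehyde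
Product: 6 4‑methoxy‑3‑(prop‑2‑en‑1‑yl)benzaldehyde
Conditions: MeI, K2CO3, acetone, reflux
Reagents that add atoms: methyl iodide, CI
Why: Williamson O‑methylation of the phenoxide; the aldehyde and allyl group are inert to these mild conditions.

**Step 4**
Reactants: 6 4‑methoxy‑3‑(prop‑2‑en‑1‑yl)benzaldehyde; 7 methyl (triphenylphosphoranylidene)acetate
Product: 8 methyl (2E)‑3‑[4‑methoxy‑3‑(prop‑2‑en‑1‑yl)phenyl]prop‑2‑enoate
Conditions: toluene, 90 °C; the few % of Z isomer removed by chromatography or recrystallisation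
Reagents that add atoms: none
Why: Wittig olefination with a stabilised ylide gives the (E)‑cinnamate under neutral conditions that cannot isomerise the allyl group.

**Step 5**
Reactants: 8 methyl (2E)‑3‑[4‑methoxy‑3‑(prop‑2‑en‑1‑yl)phenyl]prop‑2‑enoate; 9 methacrolein
Product: 10 methyl (2E)‑3‑{4‑methoxy‑3‑[(2E)‑3‑methyl‑4‑oxobut‑2‑en‑1‑yl]phenyl}prop‑2‑enoate
Conditions: Hoveyda–Grubbs II (5 mol %), 9 (10 equiv, in portions), 1,4‑benzoquinone (10 mol %), CH2Cl2, 40 °C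
Reagents that add atoms: none
Why: olefin cross‑metathesis of the only terminal alkene with the 1,1‑disubstituted enal gives the thermodynamically favoured (E)‑trisubstituted enal, the electron‑poor cinnamate being inert and benzoquinone suppressing allyl‑to‑propenyl isomerisation.

**Step 6 (key step)**
Reactants: 10 methyl (2E)‑3‑{4‑methoxy‑3‑[(2E)‑3‑methyl‑4‑oxobut‑2‑en‑1‑yl]phenyl}prop‑2‑enoate; 11 allylmagnesium bromide; 12 (+)‑B‑methoxydiisopinocampheylborane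
Product: 15 methyl (2E)‑3‑{3‑[(2E,4R)‑4‑hydroxy‑3‑methylhepta‑2,6‑dien‑1‑yl]‑4‑methoxyphenyl}prop‑2‑enoate, via allylborane 13 (not isolated), via borinate ester 14 (not isolated)
Conditions: 12 (1.5 equiv), 11 (1.4 equiv), Et2O, 0 °C→rt; Mg salts filtered off (pentane); then 10, Et2O, −100→−78 °C; NaBO3·4H2O, THF/H2O, rt
Reagents that add atoms: none
Why: Brown asymmetric allylboration through a closed chair six‑membered transition state, in which the (−)‑α‑pinene‑derived Ipc ligands deliver the allyl group to the Re face of the aldehyde (chemoselectively over the ester) to set the (R)‑carbinol, the enantiomeric reagent being known to give the (S)‑alcohol from closely related α‑methyl enals in >95 % ee.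

**Step 7**
Reactants: 15 methyl (2E)‑3‑{3‑[(2E,4R)‑4‑hydroxy‑3‑methylhepta‑2,6‑dien‑1‑yl]‑4‑methoxyphenyl}prop‑2‑enoate; 16 2‑methylbut‑2‑ene
Product: 17 methyl (2E)‑3‑{3‑[(2E,4R)‑4‑hydroxy‑3,7‑dimethylocta‑2,6‑dien‑1‑yl]‑4‑methoxyphenyl}prop‑2‑enoate
Conditions: Grubbs II (5 mol %), 16 (large excess, co‑solvent), CH2Cl2, rt–35 °C, sealed vessel
Reagents that add atoms: none
Why: olefin cross‑metathesis converts the monosubstituted alkene (the only reactive olefin; the trisubstituted alkene and the cinnamate are inert) into the prenyl terminus without touching the carbinol stereocentre.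

**Step 8**
Reactants: 17 methyl (2E)‑3‑{3‑[(2E,4R)‑4‑hydroxy‑3,7‑dimethylocta‑2,6‑dien‑1‑yl]‑4‑methoxyphenyl}prop‑2‑enoate
Product: 19 (2E)‑3‑{3‑[(2E,4R)‑4‑hydroxy‑3,7‑dimethylocta‑2,6‑dien‑1‑yl]‑4‑methoxyphenyl}prop‑2‑enoic acid, via lithium carboxylate 18 (not isolated)
Conditions: LiOH·H2O (3 equiv), THF/MeOH/H2O, rt; then 1 M HCl to pH 3, 0 °C
Reagents that add atoms: lithium hydroxide, [Li+].[OH-]
Why: saponification (BAc2) of the only ester, with the non‑epimerisable allylic carbinol stable to base and to the brief cold acidification.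

**Step 9**
Reactants: 19 (2E)‑3‑{3‑[(2E,4R)‑4‑hydroxy‑3,7‑dimethylocta‑2,6‑dien‑1‑yl]‑4‑methoxyphenyl}prop‑2‑enoic acid
Product: 21 (2E)‑3‑{3‑[(2E,4R)‑4‑acetoxy‑3,7‑dimethylocta‑2,6‑dien‑1‑yl]‑4‑methoxyphenyl}prop‑2‑enoic acid, via mixed anhydride 20 (not isolated)
Conditions: Ac2O (3 equiv), pyridine, DMAP (cat.), CH2Cl2, 0 °C→rt; then H2O/THF, rt, 2 h
Reagents that add atoms: acetic anhydride, CC(=O)OC(C)=O
Why: DMAP‑catalysed O‑acylation of the secondary allylic alcohol leaves the C–O bond and hence the (R) configuration untouched, and the transient carboxylic–acetic mixed anhydride is hydrolysed at its acetyl carbonyl in the aqueous pyridine quench while the acetate ester survives.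

**Compound list**
1 | 4‑hydroxybenzaldehyde | O=Cc1ccc(O)cc1 | starting material
2 | allyl bromide (3‑bromoprop‑1‑ene) | C=CCBr | starting material
3 | 4‑(prop‑2‑en‑1‑yloxy)benzaldehyde | C=CCOc1ccc(C=O)cc1 | intermediate
4 | 4‑oxo‑3‑(prop‑2‑en‑1‑yl)cyclohexa‑1,5‑diene‑1‑carbaldehyde (racemic Claisen dienone, not isolated) | C=CCC1C=C(C=O)C=CC1=O | intermediate
5 | 4‑hydroxy‑3‑(prop‑2‑en‑1‑yl)benzaldehyde | C=CCc1cc(C=O)ccc1O | intermediate
6 | 4‑methoxy‑3‑(prop‑2‑en‑1‑yl)benzaldehyde | C=CCc1cc(C=O)ccc1OC | intermediate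
7 | methyl (triphenylphosphoranylidene)acetate | COC(=O)C=P(c1ccccc1)(c1ccccc1)c1ccccc1 | starting material
8 | methyl (2E)‑3‑[4‑methoxy‑3‑(prop‑2‑en‑1‑yl)phenyl]prop‑2‑enoate | COC(=O)/C=C/c1ccc(OC)c(CC=C)c1 | intermediate
9 | methacrolein (2‑methylprop‑2‑enal) | CC(=C)C=O | starting material
10 | methyl (2E)‑3‑{4‑methoxy‑3‑[(2E)‑3‑methyl‑4‑oxobut‑2‑en‑1‑yl]phenyl}prop‑2‑enoate | COC(=O)/C=C/c1ccc(OC)c(C/C=C(\C)C=O)c1 | intermediate
11 | allylmagnesium bromide (1.0 M in Et2O) | C=CC[Mg]Br | starting material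
12 | (+)‑B‑methoxydiisopinocampheylborane, methoxybis[(1S,2R,3S,5S)‑2,6,6‑trimethylbicyclo[3.1.1]heptan‑3‑yl]borane (from (−)‑α‑pinene) | COB([C@H]1C[C@H]2C[C@@H]([C@@H]1C)C2(C)C)[C@H]1C[C@H]2C[C@@H]([C@@H]1C)C2(C)C | starting material
13 | B‑allyldiisopinocampheylborane of the (−)‑α‑pinene series (lIpc2B‑allyl), prop‑2‑en‑1‑ylbis[(1S,2R,3S,5S)‑2,6,6‑trimethylbicyclo[3.1.1]heptan‑3‑yl]borane (not isolated) | C=CCB([C@H]1C[C@H]2C[C@@H]([C@@H]1C)C2(C)C)[C@H]1C[C@H]2C[C@@H]([C@@H]1C)C2(C)C | intermediate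
14 | O‑(diisopinocampheylboryl) derivative of 15, (4R)‑borinate ester (not isolated) | COC(=O)/C=C/c1ccc(OC)c(C/C=C(\C)[C@@H](CC=C)OB([C@H]2C[C@H]3C[C@@H]([C@@H]2C)C3(C)C)[C@H]2C[C@H]3C[C@@H]([C@@H]2C)C3(C)C)c1 | intermediate
15 | methyl (2E)‑3‑{3‑[(2E,4R)‑4‑hydroxy‑3‑methylhepta‑2,6‑dien‑1‑yl]‑4‑methoxyphenyl}prop‑2‑enoate | COC(=O)/C=C/c1ccc(OC)c(C/C=C(\C)[C@@H](CC=C)O)c1 | intermediate
16 | 2‑methylbut‑2‑ene | CC=C(C)C | starting material
17 | methyl (2E)‑3‑{3‑[(2E,4R)‑4‑hydroxy‑3,7‑dimethylocta‑2,6‑dien‑1‑yl]‑4‑methoxyphenyl}prop‑2‑enoate | COC(=O)/C=C/c1ccc(OC)c(C/C=C(\C)[C@@H](CC=C(C)C)O)c1 | intermediate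
18 | lithium (2E)‑3‑{3‑[(2E,4R)‑4‑hydroxy‑3,7‑dimethylocta‑2,6‑dien‑1‑yl]‑4‑methoxyphenyl}prop‑2‑enoate (not isolated) | [Li+].[O-]C(=O)/C=C/c1ccc(OC)c(C/C=C(\C)[C@@H](CC=C(C)C)O)c1 | intermediate
19 | (2E)‑3‑{3‑[(2E,4R)‑4‑hydroxy‑3,7‑dimethylocta‑2,6‑dien‑1‑yl]‑4‑methoxyphenyl}prop‑2‑enoic acid | OC(=O)/C=C/c1ccc(OC)c(C/C=C(\C)[C@@H](CC=C(C)C)O)c1 | intermediate
20 | acetic (2E)‑3‑{3‑[(2E,4R)‑4‑acetoxy‑3,7‑dimethylocta‑2,6‑dien‑1‑yl]‑4‑methoxyphenyl}prop‑2‑enoic anhydride (not isolated) | CC(=O)OC(=O)/C=C/c1ccc(OC)c(C/C=C(\C)[C@@H](CC=C(C)C)OC(C)=O)c1 | intermediate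
21 | (2E)‑3‑{3‑[(2E,4R)‑4‑acetoxy‑3,7‑dimethylocta‑2,6‑dien‑1‑yl]‑4‑methoxyphenyl}prop‑2‑enoic acid (CNP0206859.1) | COc1ccc(/C=C/C(=O)O)cc1C/C=C(\C)[C@@H](CC=C(C)C)OC(C)=O | target

**Totals**
Total step count: 9. Longest linear sequence: 9 steps (1 → 21).

**Three steps most likely to fail, each with a fallback**

Step 5 (cross‑metathesis with methacrolein). The risks are allyl‑to‑propenyl isomerisation, homodimerisation of 8 and polymerisation of methacrolein. The fallback sets out from 8 and replaces the enal‑forming metathesis by an allylic C–H oxidation. Cross‑metathesis of 8 with 2‑methylbut‑2‑ene (Grubbs II, CH2Cl2, rt) gives the prenyl arene methyl (2E)‑3‑[4‑methoxy‑3‑(3‑methylbut‑2‑en‑1‑yl)phenyl]prop‑2‑enoate F1. Selenium dioxide (catalytic) with t‑BuOOH in CH2Cl2 oxidises the (E)‑methyl group selectively to the allylic alcohol methyl (2E)‑3‑{3‑[(2E)‑4‑hydroxy‑3‑methylbut‑2‑en‑1‑yl]‑4‑methoxyphenyl}prop‑2‑enoate F2, formed together with some 10. MnO2 in CH2Cl2 then takes F2 to enal 10, where the route is rejoined.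

Step 6 (Brown allylation). The risks are insufficient ee if Mg salts or higher temperature interfere, and loss of material on removing isopinocampheol. The fallback sets out from 10 and sets the stereocentre by catalytic asymmetric ketone reduction instead. Barbier allylation (Zn, allyl bromide, THF/aq NH4Cl, 0 °C) gives the racemic alcohol methyl (2E)‑3‑{3‑[(2E)‑4‑hydroxy‑3‑methylhepta‑2,6‑dien‑1‑yl]‑4‑methoxyphenyl}prop‑2‑enoate F3. Dess–Martin periodinane buffered with NaHCO3 (CH2Cl2, 0 °C, to avoid conjugation of the β,γ‑alkene) gives the ketone methyl (2E)‑3‑{4‑methoxy‑3‑[(2E)‑3‑methyl‑4‑oxohepta‑2,6‑dien‑1‑yl]phenyl}prop‑2‑enoate F4. Corey–Bakshi–Shibata reduction with (S)‑Me‑CBS (20 mol %) and catecholborane in toluene at −78 °C, with the α‑methylalkenyl group as the large substituent, gives the (R)‑alcohol 15, where the route is rejoined.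

Step 7 (cross‑metathesis to the prenyl group). The risks are incomplete conversion, Ru–H isomerisation of the allylic alcohol and minor involvement of the cinnamate. The fallback sets out from 10 and installs the whole prenyl unit directly. α‑Selective 1,2‑addition of prenylbarium chloride (prenyl chloride, Rieke barium, THF, −78 °C) gives the racemic linear carbinol methyl (2E)‑3‑{3‑[(2E)‑4‑hydroxy‑3,7‑dimethylocta‑2,6‑dien‑1‑yl]‑4‑methoxyphenyl}prop‑2‑enoate F5. Buffered Dess–Martin oxidation gives the ketone methyl (2E)‑3‑{3‑[(2E)‑3,7‑dimethyl‑4‑oxoocta‑2,6‑dien‑1‑yl]‑4‑methoxyphenyl}prop‑2‑enoate F6. (S)‑Me‑CBS/catecholborane reduction (toluene, −78 °C) gives the (R)‑alcohol 17, where the route is rejoined.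

**Further compounds**
F1 | step 5 | methyl (2E)‑3‑[4‑methoxy‑3‑(3‑methylbut‑2‑en‑1‑yl)phenyl]prop‑2‑enoate | COC(=O)/C=C/c1ccc(OC)c(CC=C(C)C)c1
F2 | step 5 | methyl (2E)‑3‑{3‑[(2E)‑4‑hydroxy‑3‑methylbut‑2‑en‑1‑yl]‑4‑methoxyphenyl}prop‑2‑enoate | COC(=O)/C=C/c1ccc(OC)c(C/C=C(\C)CO)c1
F3 | step 6 | methyl (2E)‑3‑{3‑[(2E)‑4‑hydroxy‑3‑methylhepta‑2,6‑dien‑1‑yl]‑4‑methoxyphenyl}prop‑2‑enoate (racemic) | COC(=O)/C=C/c1ccc(OC)c(C/C=C(\C)C(O)CC=C)c1
F4 | step 6 | methyl (2E)‑3‑{4‑methoxy‑3‑[(2E)‑3‑methyl‑4‑oxohepta‑2,6‑dien‑1‑yl]phenyl}prop‑2‑enoate | COC(=O)/C=C/c1ccc(OC)c(C/C=C(\C)C(=O)CC=C)c1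
F5 | step 7 | methyl (2E)‑3‑{3‑[(2E)‑4‑hydroxy‑3,7‑dimethylocta‑2,6‑dien‑1‑yl]‑4‑methoxyphenyl}prop‑2‑enoate (racemic) | COC(=O)/C=C/c1ccc(OC)c(C/C=C(\C)C(O)CC=C(C)C)c1
F6 | step 7 | methyl (2E)‑3‑{3‑[(2E)‑3,7‑dimethyl‑4‑oxoocta‑2,6‑dien‑1‑yl]‑4‑methoxyphenyl}prop‑2‑enoate | COC(=O)/C=C/c1ccc(OC)c(C/C=C(\C)C(=O)CC=C(C)C)c1
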